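The runs come from a simulation for an exercise, noise included.

I began with the easy step, the clock of the feed: the coupling partner goes in over 0.17 d.

| flask | substrate | coupling partner | remark | time |
|---|---|---|---|---|
| west | 0.025 M | 0.060 M (fed, over 4.0 h) | run made earlier; the fed solution adds 0.50 times the starting volume |  |
| south-west | 0.038 M | 0.060 M (fed, over 4.0 h) | run made earlier; the fed solution adds 0.50 times the starting volume |  |
| north | 0.050 M | 0.030 M (fed, over 4.0 h) | run made earlier; the fed solution adds 0.50 times the starting volume |  |
| flask | 0.050 M | 0.0600 M (fed, over 4.0 h) | the fed solution adds 0.50 times the starting volume | 15 d |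

| run | time / d | target / % |
|---|---|---|
| west | 0.125 | 44.2 |
| west | 0.500 | 71.5 |
| west | 2.50 | 33.5 |
| west | 12.0 | 19.9 |
| south-west | 0.125 | 39.5 |
| south-west | 0.500 | 64.4 |
| south-west | 2.50 | 31.4 |
| south-west | 12.0 | 18.7 |
| north | 0.125 | 20.5 |
| north | 0.500 | 36.6 |
| north | 2.50 | 13.4 |
| north | 12.0 | 6.6 |

(readings scatter by 0.3 percentage points)

- percent here means substrate units held: one side product counts as two
- amounts are per litre of the starting volume; all of the dose is in the solution fed
- what may be going on: substrate + coupling partner <-> target + released group; substrate + target -> side product; target <-> isomer of the product; released group -> by-product carried off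

- the moment within 15 d at which there is most target
- the amount of target, in percent of the substrate charged, at that time

The next rung I read from the west run, whose target fell from 71.5% at 0.500 d to 33.5% at 2.50 d and stood at 19.9% at 12.0 d. Taking that last reading as the late level, I got h = 1.04 d, the time in which target's excess over its late level halves (a relaxation half-time). The feed is shorter than h, so I expected the flask to lose little target during the feed and to peak soon after it, before 0.500 d. The top rung is the 15 d allowed, which is 14.4 times h, so I expected target in the flask to stop changing long before the end.

The forecast gave 60% at 0.4 d: “Formation then equals loss at about 0.4 d, just after the end of feeding.”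

The flask gave 59.3% at 0.333 d, so the forecast's amount stood within tolerance and its time was too high by a factor of 1.20.

    substrate + coupling partner ⇌ target + released group (K = 3.00, k = 0.00420 M⁻¹ s⁻¹)
    substrate + target → side product (k = 2.80 × 10⁻⁴ M⁻¹ s⁻¹)
    target ⇌ isomer of the product (K = 3.70, k = 6.70 × 10⁻⁶ s⁻¹)
    released group → by-product carried off (k = 3.30 × 10⁻⁵ s⁻¹)

Target's half-life by the forward step to the isomer alone, 1.2 d, is short against 15 d. At 7.50 d, already 7.21 times h, the flask held target 17.4%, and at 15.0 d it held 17.0% beside isomer 63.0%, a ratio of 0.270. For the neighbour with 0.020 M of substrate, 14.4 times h again pointed to that same ratio at the end. That neighbour ended with target 20.3% and isomer 74.9%, a ratio of 0.271.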